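**Assumption:** the SMILES is read literally. In tetralin numbering of the target (C1 quaternary, C2 CH‑isopropenyl, C4 ketone, C5/C7/C8 hydroxyls, C6 isopropyl) this is (1R,2S), with the isopropenyl group and the propanoic acid chain cis on ring B.

## Retrosynthetic overview

1. Target ⇐ hydrolysis of its seven‑membered aryl lactone (acid chain onto the C8 phenol); the C2 isopropenyl group ⇐ ligand‑controlled Rh 1,4‑addition to the ring‑B enone.
2. Keto lactone (C8–O bond, quaternary C1 stereocentre) ⇐ enantioselective desymmetrising Baeyer–Villiger oxidation of a Cs‑symmetric 7,9‑dihydroxy‑8‑isopropyl‑3a‑methylphenalene‑1,6‑dione. Its two enantiotopic tetralone rings are the future ketone ring and the future acid chain.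
3. Symmetric diketone ⇐ Friedel–Crafts isopropylation and twofold ketone‑directed C–H hydroxylation of 3a‑methylphenalene‑1,6‑dione ⇐ benzene + a C8 lactone acid ⇐ diethyl 4‑oxoheptanedioate + MeMgBr.
4. Ring order: arene (ring C, from benzene) → both six‑membered ketone rings closed together → one ring expanded to the lactone and later opened; the other stays as ring B.

## Route

**Step 1**
Reactants: 1 diethyl 4‑oxoheptanedioate, 2 methylmagnesium bromide
Product: 4 3‑(2‑methyl‑5‑oxooxolan‑2‑yl)propanoic acid (racemic), via lactone ethyl ester 3 (not isolated)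
Conditions: MeMgBr (1.05 equiv), THF, −78 to 0 °C; then aq. NaOH, 25 °C; then aq. HCl to pH 1
Reagents that add atoms: sodium hydroxide ([Na+].[OH-])
Why: Chemoselective Grignard 1,2‑addition to the ketone (faster than to the esters at −78 °C) gives a tertiary alkoxide that lactonises, and saponification/acidification returns the γ‑lactone acid; its stereocentre is irrelevant because it becomes a prochiral carbon in step 2.

**Step 2**
Reactants: 4 3‑(2‑methyl‑5‑oxooxolan‑2‑yl)propanoic acid, 5 benzene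
Product: 8 3a‑methyl‑2,3,3a,4,5,6‑hexahydro‑1H‑phenalene‑1,6‑dione, via diacid 6 (not isolated), via keto acid 7 (not isolated)
Conditions: AlCl3 (3.5 equiv), benzene (solvent), 25 to 60 °C; aq. HCl quench, evaporate; then Eaton's reagent (P2O5 in MeSO3H), 80 °C
Reagents that add atoms: none
Why: Friedel–Crafts alkylation (AlCl3 ionises the tertiary lactone C–O bond and the cation alkylates benzene) followed by twofold intramolecular Friedel–Crafts acylation, the second ring closing meta to the first acyl group, gives the achiral Cs‑symmetric peri‑fused diketone.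

**Step 3**
Reactants: 8 3a‑methyl‑2,3,3a,4,5,6‑hexahydro‑1H‑phenalene‑1,6‑dione
Product: 10 7,9‑dihydroxy‑3a‑methyl‑2,3,3a,4,5,6‑hexahydro‑1H‑phenalene‑1,6‑dione, via bis(trifluoroacetate) 9 (not isolated)
Conditions: Pd(OAc)2 (10 mol %), K2S2O8 (3 equiv), CF3CO2H/(CF3CO)2O 9:1, 80 °C; then H2O/THF, 25 °C
Reagents that add atoms: trifluoroacetic acid (OC(=O)C(F)(F)F)
Why: Ketone‑directed ortho C–H oxygenation: each carbonyl guides divalent palladium to its only ortho C–H (five‑membered palladacycle), persulfate oxidises it to a tetravalent palladium trifluoroacetate, and C–O reductive elimination gives the aryl trifluoroacetates, which hydrolyse on work‑up.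

**Step 4**
Reactants: 10 7,9‑dihydroxy‑3a‑methyl‑2,3,3a,4,5,6‑hexahydro‑1H‑phenalene‑1,6‑dione, 11 propan‑2‑ol
Product: 12 7,9‑dihydroxy‑3a‑methyl‑8‑(propan‑2‑yl)‑2,3,3a,4,5,6‑hexahydro‑1H‑phenalene‑1,6‑dione
Conditions: i‑PrOH (3 equiv), MeSO3H, 60 °C
Reagents that add atoms: none
Why: Friedel–Crafts alkylation at the only free ring position, which is ortho to both hydroxyls and meta to both acyl groups, so no regioisomer is possible and the mirror symmetry is kept.

**Step 5**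
Reactants: 12 7,9‑dihydroxy‑3a‑methyl‑8‑(propan‑2‑yl)‑2,3,3a,4,5,6‑hexahydro‑1H‑phenalene‑1,6‑dione
Product: 13 8‑lactone of 3‑[(1S)‑5,7,8‑trihydroxy‑1‑methyl‑4‑oxo‑6‑(propan‑2‑yl)‑1,2,3,4‑tetrahydronaphthalen‑1‑yl]propanoic acid
Conditions: Sc(OTf)3 (10 mol %), chiral N,N′‑dioxide ligand (pipecolic‑acid‑derived, 2,6‑diisopropylanilide arms, 12 mol %; ligand antipode chosen by screening, configuration of 13 secured by X‑ray), mCPBA (1.0 equiv), EtOAc, −20 °C
Reagents that add atoms: mCPBA (OOC(=O)c1cccc(Cl)c1)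
Why: Proposed new method: catalytic enantioselective desymmetrising Baeyer–Villiger (Dakin‑type) oxidation of a Cs‑symmetric bis(aryl ketone) — the chiral trivalent scandium Lewis acid chelates one o‑hydroxyaryl ketone (phenol O and C=O) and its ligand pocket distinguishes the two enantiotopic carbonyls on either side of the mirror plane through C3a; the peracid adds to the bound carbonyl and the electron‑rich aryl carbon (ortho and para hydroxyls) migrates in the Criegee intermediate, forming the C8–O bond and the seven‑membered aryl lactone and fixing the quaternary centre as S; any second oxidation should consume mainly the minor enantiomer of 13 (its remaining ketone is the catalyst‑matched one), which would raise ee; closest known reaction types are the Sc(OTf)3/N,N′‑dioxide‑ and chiral‑phosphoric‑acid‑catalysed asymmetric Baeyer–Villiger desymmetrisation of prochiral cyclobutanones and 4‑substituted cyclohexanones, the Dakin oxidation of o‑hydroxyaryl ketones and the peracid ring expansion of 1‑tetralones to benzoxepinones.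

**Step 6**
Reactants: 13 keto lactone
Product: 16 8‑lactone of 3‑[(1R)‑5,7,8‑trihydroxy‑1‑methyl‑4‑oxo‑6‑(propan‑2‑yl)‑1,4‑dihydronaphthalen‑1‑yl]propanoic acid, via tris(trimethylsilyl) derivative 14 (not isolated), via enone bis(trimethylsilyl) ether 15 (not isolated)
Conditions: Me3SiOTf (3.3 equiv), Et3N (4 equiv), CH2Cl2, 0 °C; then Pd(OAc)2 (10 mol %), O2 (1 atm), DMSO, 25 °C; then aq. citric acid, THF, 0 °C
Reagents that add atoms: none
Why: Saegusa–Ito oxidation: soft enolisation silylates the two phenols and turns the only ketone into its silyl enol ether (the aryl ester is not enolised), and palladium‑mediated β‑hydride elimination gives the enone; the quaternary centre blocks aromatisation and is untouched (descriptor changes S to R by CIP priority only).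

**Step 7**
Reactants: 16 enone lactone, 17 4,4,5,5‑tetramethyl‑2‑(prop‑1‑en‑2‑yl)‑1,3,2‑dioxaborolane
Product: 18 8‑lactone of 3‑[(1R,2S)‑5,7,8‑trihydroxy‑1‑methyl‑4‑oxo‑6‑(propan‑2‑yl)‑2‑(prop‑1‑en‑2‑yl)‑1,2,3,4‑tetrahydronaphthalen‑1‑yl]propanoic acid
Conditions: [Rh(OH)((S)‑binap)]2 (3 mol %), 17 (3 equiv), 1,4‑dioxane/H2O 10:1, 50 °C, Ar
Reagents that add atoms: none
Why: Hayashi–Miyaura rhodium‑catalysed asymmetric 1,4‑addition: in the planar naphthalenone ring the methyl and the CH2 of the lactone arm flank C2 symmetrically (about ±60° out of plane), so the substrate has essentially no facial bias and the ligand decides; (S)‑binap, applying the same facial sense that gives 3S adducts with cyclohex‑2‑enone, sets C2 as S (isopropenyl cis to the lactone arm), the antipode being used if the opposite sense is found; free phenols and the aryl lactone tolerate the neutral aqueous conditions.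

**Step 8**
Reactants: 18 isopropenyl keto lactone
Product: 19 3‑[(1R,2S)‑5,7,8‑trihydroxy‑1‑methyl‑4‑oxo‑6‑(propan‑2‑yl)‑2‑(prop‑1‑en‑2‑yl)‑1,2,3,4‑tetrahydronaphthalen‑1‑yl]propanoic acid
Conditions: LiOH (4 equiv), THF/H2O (degassed, Ar), 0 to 25 °C; then 1 M HCl to pH 2
Reagents that add atoms: lithium hydroxide ([Li+].[OH-])
Why: Saponification of the aryl lactone frees the C8 phenol and the propanoic acid; air is excluded because the 1,2,4‑triol oxidises under base, the isopropenyl group is inert, and neither stereocentre is epimerisable (C1 quaternary, C2 β to the ketone).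

## Compound list

1 | diethyl 4‑oxoheptanedioate | CCOC(=O)CCC(=O)CCC(=O)OCC | starting material
2 | methylmagnesium bromide | C[Mg]Br | starting material
3 | ethyl 3‑(2‑methyl‑5‑oxooxolan‑2‑yl)propanoate (racemic) | CCOC(=O)CCC1(C)CCC(=O)O1 | intermediate
4 | 3‑(2‑methyl‑5‑oxooxolan‑2‑yl)propanoic acid (racemic) | OC(=O)CCC1(C)CCC(=O)O1 | intermediate
5 | benzene | c1ccccc1 | starting material
6 | 4‑methyl‑4‑phenylheptanedioic acid | OC(=O)CCC(C)(CCC(=O)O)c1ccccc1 | intermediate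
7 | 3‑(1‑methyl‑4‑oxo‑1,2,3,4‑tetrahydronaphthalen‑1‑yl)propanoic acid (racemic) | OC(=O)CCC1(C)CCC(=O)c2ccccc12 | intermediate
8 | 3a‑methyl‑2,3,3a,4,5,6‑hexahydro‑1H‑phenalene‑1,6‑dione (achiral) | CC12CCC(=O)c3cccc(C(=O)CC1)c32 | intermediate
9 | 3a‑methyl‑1,6‑dioxo‑2,3,3a,4,5,6‑hexahydro‑1H‑phenalene‑7,9‑diyl bis(trifluoroacetate) | CC12CCC(=O)c3c(OC(=O)C(F)(F)F)cc(OC(=O)C(F)(F)F)c(C(=O)CC1)c32 | intermediate
10 | 7,9‑dihydroxy‑3a‑methyl‑2,3,3a,4,5,6‑hexahydro‑1H‑phenalene‑1,6‑dione | CC12CCC(=O)c3c(O)cc(O)c(C(=O)CC1)c32 | intermediate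
11 | propan‑2‑ol | CC(C)O | starting material
12 | 7,9‑dihydroxy‑3a‑methyl‑8‑(propan‑2‑yl)‑2,3,3a,4,5,6‑hexahydro‑1H‑phenalene‑1,6‑dione (achiral, Cs) | CC12CCC(=O)c3c(O)c(C(C)C)c(O)c(C(=O)CC1)c32 | intermediate
13 | 8‑lactone of 3‑[(1S)‑5,7,8‑trihydroxy‑1‑methyl‑4‑oxo‑6‑(propan‑2‑yl)‑1,2,3,4‑tetrahydronaphthalen‑1‑yl]propanoic acid | C[C@@]12CCC(=O)Oc3c(O)c(C(C)C)c(O)c(C(=O)CC1)c32 | intermediate
14 | tris(trimethylsilyl) derivative of 13: 5‑O‑ and 7‑O‑silyl ethers, C4 silyl enol ether (C3=C4); (1R) by CIP, same spatial arrangement | C[C@@]12CCC(=O)Oc3c(O[Si](C)(C)C)c(C(C)C)c(O[Si](C)(C)C)c(C(O[Si](C)(C)C)=CC1)c32 | intermediate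
15 | 5,7‑bis(trimethylsilyl) ether of 16, (1R) | C[C@@]12CCC(=O)Oc3c(O[Si](C)(C)C)c(C(C)C)c(O[Si](C)(C)C)c(C(=O)C=C1)c32 | intermediate
16 | 8‑lactone of 3‑[(1R)‑5,7,8‑trihydroxy‑1‑methyl‑4‑oxo‑6‑(propan‑2‑yl)‑1,4‑dihydronaphthalen‑1‑yl]propanoic acid | C[C@@]12CCC(=O)Oc3c(O)c(C(C)C)c(O)c(C(=O)C=C1)c32 | intermediate
17 | 4,4,5,5‑tetramethyl‑2‑(prop‑1‑en‑2‑yl)‑1,3,2‑dioxaborolane | CC(=C)B1OC(C)(C)C(C)(C)O1 | starting material
18 | 8‑lactone of 3‑[(1R,2S)‑5,7,8‑trihydroxy‑1‑methyl‑4‑oxo‑6‑(propan‑2‑yl)‑2‑(prop‑1‑en‑2‑yl)‑1,2,3,4‑tetrahydronaphthalen‑1‑yl]propanoic acid | C=C(C)[C@@H]1CC(=O)c2c(O)c(C(C)C)c(O)c3OC(=O)CC[C@@]1(C)c23 | intermediate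
19 | 3‑[(1R,2S)‑5,7,8‑trihydroxy‑1‑methyl‑4‑oxo‑6‑(propan‑2‑yl)‑2‑(prop‑1‑en‑2‑yl)‑1,2,3,4‑tetrahydronaphthalen‑1‑yl]propanoic acid | C=C(C)[C@@H]1CC(=O)c2c(O)c(C(C)C)c(O)c(O)c2[C@]1(C)CCC(=O)O | target

## Step count and risks

Total steps: 8. Longest linear sequence: 8.

**Step 5 (the proposed new oxidation).** Enantiotopic‑group selectivity and mono‑oxidation are unproven. Fallback with known chemistry, setting out from 12 and returning at 13: Noyori transfer hydrogenation (RuCl(p‑cymene)[(R,R)‑TsDPEN], HCO2H/Et3N, 25 °C; catalyst antipode chosen so that the surviving ketone is the one destined to become the lactone) reduces one of the two enantiotopic aryl ketones to give the hydroxy ketone (3aS,6R)‑6,7,9‑trihydroxy‑3a‑methyl‑8‑(propan‑2‑yl)‑2,3,3a,4,5,6‑hexahydro‑1H‑phenalen‑1‑one F4. The single remaining ketone then undergoes an ordinary Dakin‑type Baeyer–Villiger oxidation (mCPBA, NaHCO3, CH2Cl2, 0 °C) to the hydroxy lactone, the 8‑lactone of 3‑[(1S,4R)‑4,5,7,8‑tetrahydroxy‑1‑methyl‑6‑(propan‑2‑yl)‑1,2,3,4‑tetrahydronaphthalen‑1‑yl]propanoic acid F5. MnO2 (CH2Cl2, 25 °C) re‑oxidises the benzylic alcohol and gives 13; the carbinol configuration is erased.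

**Step 7 (ligand‑controlled addition).** The β‑carbon is next to the quaternary centre and stereocontrol rests on the ligand alone. Fallback: set C2 under substrate control before the ring expansion, where both rings fused to the arene are six‑membered and the C3a methyl is axial. It sets out from 12, returns at 19 and replaces steps 5 to 8.
- 12 is silylated (t‑BuMe2SiOTf, 2,6‑lutidine, CH2Cl2) to 7,9‑bis[(tert‑butyldimethylsilyl)oxy]‑3a‑methyl‑8‑(propan‑2‑yl)‑2,3,3a,4,5,6‑hexahydro‑1H‑phenalene‑1,6‑dione F6.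
- Enantioselective deprotonation with lithium (R,R)‑bis(1‑phenylethyl)amide/LiCl and in situ Me3SiCl (THF, −100 °C; base antipode by screening) gives the mono(trimethylsilyl enol ether) (3aR)‑7,9‑bis[(tert‑butyldimethylsilyl)oxy]‑3a‑methyl‑8‑(propan‑2‑yl)‑6‑[(trimethylsilyl)oxy]‑2,3,3a,4‑tetrahydro‑1H‑phenalen‑1‑one F7.
- Pd(OAc)2 (MeCN, 25 °C) gives the enone diketone (3aR)‑7,9‑bis[(tert‑butyldimethylsilyl)oxy]‑3a‑methyl‑8‑(propan‑2‑yl)‑2,3‑dihydro‑1H‑phenalene‑1,6(3aH)‑dione F8.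
- (CH2=C(CH3))2CuLi (THF, −78 °C) adds anti to the axial methyl, and the enolate is trapped with N‑(5‑chloropyridin‑2‑yl)triflimide as the enol triflate (3aR,4S)‑7,9‑bis[(tert‑butyldimethylsilyl)oxy]‑3a‑methyl‑1‑oxo‑8‑(propan‑2‑yl)‑4‑(prop‑1‑en‑2‑yl)‑2,3,3a,4‑tetrahydro‑1H‑phenalen‑6‑yl trifluoromethanesulfonate F9. This leaves a single ketone.
- LiOH with 1.1 equiv H2O2 (THF/H2O, 0 °C) removes the aryl silyl ethers and performs the Dakin oxidation of that ketone; HOO− does not touch the isopropenyl group. Excess LiOH (25 °C) then opens the lactone and cleaves the S–O bond of the triflate to the ketone, and HCl gives 19.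

**Step 3 (twofold C–H hydroxylation).** The second palladation must occur on a ring that already carries a trifluoroacetoxy group. Fallback: bring both oxygens in with the arene. It sets out from 1 and returns at 10.
- 3,5‑Dimethoxyphenylmagnesium chloride (THF, −78 °C) adds to the ketone of 1 and the alkoxide lactonises to ethyl 3‑[2‑(3,5‑dimethoxyphenyl)‑5‑oxooxolan‑2‑yl]propanoate F1.
- Reetz methylation of the tertiary benzylic C–O bond (Me2TiCl2 from Me2Zn and TiCl4, CH2Cl2, −30 to 0 °C) gives 7‑ethyl hydrogen 4‑(3,5‑dimethoxyphenyl)‑4‑methylheptanedioate F2.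
- Polyphosphoric acid (90 °C) closes both rings at the positions ortho/para to the methoxy groups to give 7,9‑dimethoxy‑3a‑methyl‑2,3,3a,4,5,6‑hexahydro‑1H‑phenalene‑1,6‑dione F3.
- BCl3 (CH2Cl2, 0 °C) cleaves both methyl ethers, each chelated to a peri ketone, and gives 10.

Further compounds
F1 | step 3 | ethyl 3‑[2‑(3,5‑dimethoxyphenyl)‑5‑oxooxolan‑2‑yl]propanoate (racemic) | CCOC(=O)CCC1(c2cc(OC)cc(OC)c2)CCC(=O)O1
F2 | step 3 | 7‑ethyl hydrogen 4‑(3,5‑dimethoxyphenyl)‑4‑methylheptanedioate (racemic) | CCOC(=O)CCC(C)(CCC(=O)O)c1cc(OC)cc(OC)c1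
F3 | step 3 | 7,9‑dimethoxy‑3a‑methyl‑2,3,3a,4,5,6‑hexahydro‑1H‑phenalene‑1,6‑dione | CC12CCC(=O)c3c(OC)cc(OC)c(C(=O)CC1)c32
F4 | step 5 | (3aS,6R)‑6,7,9‑trihydroxy‑3a‑methyl‑8‑(propan‑2‑yl)‑2,3,3a,4,5,6‑hexahydro‑1H‑phenalen‑1‑one | C[C@@]12CCC(=O)c3c(O)c(C(C)C)c(O)c([C@H](O)CC1)c32
F5 | step 5 | 8‑lactone of 3‑[(1S,4R)‑4,5,7,8‑tetrahydroxy‑1‑methyl‑6‑(propan‑2‑yl)‑1,2,3,4‑tetrahydronaphthalen‑1‑yl]propanoic acid | C[C@@]12CCC(=O)Oc3c(O)c(C(C)C)c(O)c([C@H](O)CC1)c32
F6 | step 7 | 7,9‑bis[(tert‑butyldimethylsilyl)oxy]‑3a‑methyl‑8‑(propan‑2‑yl)‑2,3,3a,4,5,6‑hexahydro‑1H‑phenalene‑1,6‑dione | CC12CCC(=O)c3c(O[Si](C)(C)C(C)(C)C)c(C(C)C)c(O[Si](C)(C)C(C)(C)C)c(C(=O)CC1)c32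
F7 | step 7 | (3aR)‑7,9‑bis[(tert‑butyldimethylsilyl)oxy]‑3a‑methyl‑8‑(propan‑2‑yl)‑6‑[(trimethylsilyl)oxy]‑2,3,3a,4‑tetrahydro‑1H‑phenalen‑1‑one | C[C@@]12CCC(=O)c3c(O[Si](C)(C)C(C)(C)C)c(C(C)C)c(O[Si](C)(C)C(C)(C)C)c(C(O[Si](C)(C)C)=CC1)c32
F8 | step 7 | (3aR)‑7,9‑bis[(tert‑butyldimethylsilyl)oxy]‑3a‑methyl‑8‑(propan‑2‑yl)‑2,3‑dihydro‑1H‑phenalene‑1,6(3aH)‑dione | C[C@@]12CCC(=O)c3c(O[Si](C)(C)C(C)(C)C)c(C(C)C)c(O[Si](C)(C)C(C)(C)C)c(C(=O)C=C1)c32
F9 | step 7 | (3aR,4S)‑7,9‑bis[(tert‑butyldimethylsilyl)oxy]‑3a‑methyl‑1‑oxo‑8‑(propan‑2‑yl)‑4‑(prop‑1‑en‑2‑yl)‑2,3,3a,4‑tetrahydro‑1H‑phenalen‑6‑yl trifluoromethanesulfonate | C=C(C)[C@@H]1C=C(OS(=O)(=O)C(F)(F)F)c2c(O[Si](C)(C)C(C)(C)C)c(C(C)C)c(O[Si](C)(C)C(C)(C)C)c3C(=O)CC[C@@]1(C)c23
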